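## Retrosynthetic overview

The target is (R)-1,1-bis(2,4,5-trimethoxyphenyl)propan-2-ol. C1 is the methine carrying rings A and B, C2 is the carbinol carbon and the only stereocenter, and C3 is the methyl group.
The plan rests on one feature. C1 is a latent carbocation, with ortho and para methoxy donors on both ring A and ring B, and it is bonded to C2, whose oxygen makes C2 the alpha-carbon of a glycolate enolate. The C1-C2 bond is therefore the one cut.
Forward, the chlorotitanium enolate of a chiral N-(benzyloxyacetyl)oxazolidinone captures the diarylmethyl cation released from its methyl ether. This makes C1-C2 and sets C2.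
The imide carbonyl carbon is then taken down to the C3 methyl (CH2OH, CH2OTs, CH3), and the benzyl ether is removed last.
No ring is formed: rings A and B are bought as the aryl bromide and the aldehyde and are joined at C1 by aryllithium addition.

Key step: step 4

Assumption: the descriptor in the given SMILES reads as (R) at C2, and C1 is not stereogenic because rings A and B are identical, so C2 is the only center the route has to control.

## Route

Step 1
Reactants: 1 (R)-4-benzyl-2-oxazolidinone; 2 benzyloxyacetyl chloride
Product: 4 (R)-4-benzyl-3-(benzyloxyacetyl)oxazolidin-2-one, via N-lithio oxazolidinone 3 (not isolated)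
Conditions: n-BuLi (1.0 equiv), THF, -78 °C; then 2 (1.1 equiv), -78 to 0 °C
Reagents that add atoms: none
Why: N-acylation of a lithiated oxazolidinone by an acid chloride is fast at low temperature and does not touch the C4 stereocenter of the auxiliary.

Step 2
Reactants: 5 1-bromo-2,4,5-trimethoxybenzene; 6 2,4,5-trimethoxybenzaldehyde
Product: 9 bis(2,4,5-trimethoxyphenyl)methanol, via 2,4,5-trimethoxyphenyllithium 7 (not isolated), via lithium diarylmethoxide 8 (not isolated)
Conditions: n-BuLi (1.05 equiv), THF, -78 °C; then 6, -78 to 0 °C; quench H2O (no acid in the work-up)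
Reagents that add atoms: none
Why: Bromine-lithium exchange at -78 °C gives an aryllithium stabilized by its ortho-methoxy group, and its 1,2-addition to the non-enolizable aldehyde joins rings A and B at C1, which is not stereogenic because the rings are identical.

Step 3
Reactants: 9 bis(2,4,5-trimethoxyphenyl)methanol
Product: 11 bis(2,4,5-trimethoxyphenyl)methyl methyl ether, via sodium diarylmethoxide 10 (not isolated)
Conditions: NaH (1.5 equiv), THF-DMF, 0 °C; MeI (2 equiv), 0 °C to rt
Reagents that add atoms: iodomethane (MeI), CI
Why: In this Williamson ether synthesis the alkoxide is methylated by MeI in an SN2 step, and the basic medium avoids the acid-triggered ionization to which the hexamethoxy benzhydrol is prone.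

Step 4
Reactants: 4 (R)-4-benzyl-3-(benzyloxyacetyl)oxazolidin-2-one; 11 bis(2,4,5-trimethoxyphenyl)methyl methyl ether
Product: 14 (R)-4-benzyl-3-[(S)-2-benzyloxy-3,3-bis(2,4,5-trimethoxyphenyl)propanoyl]oxazolidin-2-one, via chlorotitanium Z-enolate 12 (not isolated), via bis(2,4,5-trimethoxyphenyl)methyl cation 13 (not isolated)
Conditions: 4, TiCl4 (1.05 equiv), CH2Cl2, -78 °C; i-Pr2NEt (1.1 equiv), -78 °C, 1 h; 11, then TiCl4 (1.0 equiv) dropwise, -78 to -20 °C; quench H2O
Reagents that add atoms: none
Why: TiCl4 binds the imide and i-Pr2NEt removes the acidified alpha proton (soft enolization) to give Z-enolate 12, in which hexacoordinate tetravalent titanium can hold the enolate oxygen, the ring carbonyl oxygen and the benzyloxy oxygen in one plane; the second portion of TiCl4 abstracts methoxide from 11 in the presence of the enolate, and the enolate carbon C2 captures cation 13 through an open transition state. The closest known reaction type is the Lewis acid mediated SN1-type alkylation of chlorotitanium enolates of chiral N-acyl oxazolidinones and thiazolidinethiones by orthoesters, acetals and diarylmethyl ethers. No ring is closed; one skeletal bond, C1-C2, is made. C2 is the only new stereocenter and is controlled by the C4 benzyl group of the (R)-auxiliary, which covers one face of the chelated enolate so that 13 arrives on the open Si face of C2, the same sense as in alkali-metal enolate alkylation, giving (S) in 14. The step needs diastereofacial selectivity and C- over O-alkylation; the first is secured by the chelate that fixes the auxiliary rotamer together with the bulk of 13, the second by the strong Ti-O bond. Cation 13 suits the step because the ortho and para methoxy groups of rings A and B allow ionization at low temperature, it has no beta hydrogen to lose, and its identical rings leave C1 non-stereogenic.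

Step 5
Reactants: 14 (R)-4-benzyl-3-[(S)-2-benzyloxy-3,3-bis(2,4,5-trimethoxyphenyl)propanoyl]oxazolidin-2-one
Product: 16 (S)-2-benzyloxy-3,3-bis(2,4,5-trimethoxyphenyl)propan-1-ol, via alpha-benzyloxy aldehyde 15 (not isolated)
Conditions: LiBH4 (2 equiv), H2O (2 equiv), Et2O-THF, 0 °C
Reagents that add atoms: none
Why: In this reductive cleavage of an N-acyl oxazolidinone, hydride adds to the exocyclic imide carbonyl, the auxiliary anion leaves, and aldehyde 15 is reduced at once, so its alpha-carbon has no time to epimerize and C2 keeps its configuration.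

Step 6
Reactants: 16 (S)-2-benzyloxy-3,3-bis(2,4,5-trimethoxyphenyl)propan-1-ol
Product: 17 (S)-2-benzyloxy-3,3-bis(2,4,5-trimethoxyphenyl)propyl p-toluenesulfonate
Conditions: TsCl (1.3 equiv), Et3N (2 equiv), DMAP (cat.), CH2Cl2, 0 °C to rt
Reagents that add atoms: p-toluenesulfonyl chloride (TsCl), Cc1ccc(cc1)S(=O)(=O)Cl
Why: DMAP-catalysed O-sulfonylation of the only free hydroxyl, a primary one, breaks no bond at C2.

Step 7
Reactants: 17 (S)-2-benzyloxy-3,3-bis(2,4,5-trimethoxyphenyl)propyl p-toluenesulfonate
Product: 18 (R)-2-benzyloxy-1,1-bis(2,4,5-trimethoxyphenyl)propane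
Conditions: LiEt3BH (3 equiv), THF, 0 °C to rt
Reagents that add atoms: none
Why: SN2 displacement of a primary sulfonate by hydride from the strongly nucleophilic LiEt3BH turns CH2OTs into the C3 methyl without touching C2, whose descriptor changes from (S) to (R) only because CH3 ranks below C1, and staying at or below room temperature spares the aryl methyl ethers.

Step 8
Reactants: 18 (R)-2-benzyloxy-1,1-bis(2,4,5-trimethoxyphenyl)propane
Product: 19 (R)-1,1-bis(2,4,5-trimethoxyphenyl)propan-2-ol
Conditions: H2 (1 atm), Pd/C (10 wt% Pd on carbon), EtOH-EtOAc, rt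
Reagents that add atoms: none
Why: In this catalytic hydrogenolysis of a benzyl ether only the O-CH2Ph bond is benzylic to oxygen, since the C2-O bond is homobenzylic and C1 carries no heteroatom, so the hydroxyl is freed with C2 unchanged as (R).

## Compound list

1 | (R)-4-benzyl-2-oxazolidinone | O=C1N[C@H](Cc2ccccc2)CO1 | starting material
2 | benzyloxyacetyl chloride | O=C(Cl)COCc1ccccc1 | starting material
3 | N-lithio derivative of (R)-4-benzyl-2-oxazolidinone | [Li]N1[C@H](Cc2ccccc2)COC1=O | intermediate
4 | (R)-4-benzyl-3-(benzyloxyacetyl)oxazolidin-2-one | O=C(COCc1ccccc1)N1[C@H](Cc2ccccc2)COC1=O | intermediate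
5 | 1-bromo-2,4,5-trimethoxybenzene | COc1cc(OC)c(Br)cc1OC | starting material
6 | 2,4,5-trimethoxybenzaldehyde | COc1cc(OC)c(C=O)cc1OC | starting material
7 | 2,4,5-trimethoxyphenyllithium | [Li]c1cc(OC)c(OC)cc1OC | intermediate
8 | lithium bis(2,4,5-trimethoxyphenyl)methoxide | [Li+].[O-]C(c1cc(OC)c(OC)cc1OC)c1cc(OC)c(OC)cc1OC | intermediate
9 | bis(2,4,5-trimethoxyphenyl)methanol | OC(c1cc(OC)c(OC)cc1OC)c1cc(OC)c(OC)cc1OC | intermediate
10 | sodium bis(2,4,5-trimethoxyphenyl)methoxide | [Na+].[O-]C(c1cc(OC)c(OC)cc1OC)c1cc(OC)c(OC)cc1OC | intermediate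
11 | bis(2,4,5-trimethoxyphenyl)methyl methyl ether | COC(c1cc(OC)c(OC)cc1OC)c1cc(OC)c(OC)cc1OC | intermediate
12 | trichlorotitanium Z-enolate of 4 (OTi and OBn cis) | Cl[Ti](Cl)(Cl)O/C(=C\OCc1ccccc1)N1[C@H](Cc2ccccc2)COC1=O | intermediate
13 | bis(2,4,5-trimethoxyphenyl)methyl cation, counter-ion [TiCl4(OMe)]- | COc1cc(OC)c([CH+]c2cc(OC)c(OC)cc2OC)cc1OC.CO[Ti-](Cl)(Cl)(Cl)Cl | intermediate
14 | (R)-4-benzyl-3-[(S)-2-benzyloxy-3,3-bis(2,4,5-trimethoxyphenyl)propanoyl]oxazolidin-2-one | COc1cc(OC)c(C(c2cc(OC)c(OC)cc2OC)[C@@H](C(=O)N2[C@H](Cc3ccccc3)COC2=O)OCc2ccccc2)cc1OC | intermediate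
15 | (S)-2-benzyloxy-3,3-bis(2,4,5-trimethoxyphenyl)propanal | COc1cc(OC)c(C(c2cc(OC)c(OC)cc2OC)[C@@H](C=O)OCc2ccccc2)cc1OC | intermediate
16 | (S)-2-benzyloxy-3,3-bis(2,4,5-trimethoxyphenyl)propan-1-ol | COc1cc(OC)c(C(c2cc(OC)c(OC)cc2OC)[C@@H](CO)OCc2ccccc2)cc1OC | intermediate
17 | (S)-2-benzyloxy-3,3-bis(2,4,5-trimethoxyphenyl)propyl p-toluenesulfonate | COc1cc(OC)c(C(c2cc(OC)c(OC)cc2OC)[C@@H](COS(=O)(=O)c2ccc(C)cc2)OCc2ccccc2)cc1OC | intermediate
18 | (R)-2-benzyloxy-1,1-bis(2,4,5-trimethoxyphenyl)propane | COc1cc(OC)c(C(c2cc(OC)c(OC)cc2OC)[C@@H](C)OCc2ccccc2)cc1OC | intermediate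
19 | (R)-1,1-bis(2,4,5-trimethoxyphenyl)propan-2-ol | COc1cc(OC)c(C(c2cc(OC)c(OC)cc2OC)[C@@H](C)O)cc1OC | target

## Step count and risks

Total step count: 8.
Longest linear sequence: 7 steps (steps 2 to 8, from 5 and 6). Step 1 is the side branch that joins at step 4.

**Step 4 (key step).** Four processes could hurt this step:
- Titanium may release the ring carbonyl, because the benzyloxy oxygen or the extra TiCl4 competes for its coordination sites. This frees the auxiliary rotamer and erodes facial selectivity.
- The vicinal 4,5-dimethoxy pairs of 11 may tie up TiCl4 and slow ionization.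
- The cation may undergo Friedel-Crafts self-condensation with the electron-rich rings of unreacted ether.
- The two ortho-methoxy groups crowd C1 and may slow capture by the enolate.

A minor diastereomer should be removable by chromatography or crystallization, since the auxiliary is still attached in 14.

The fallback buys C2 from the chiral pool and quenches the C1 cation with hydride instead of carbon. It sets out from 5. Bromine-lithium exchange as in step 2 gives 7. A little over two equivalents of 7 are added to methyl (R)-2-(benzyloxy)propanoate (C[C@@H](OCc1ccccc1)C(=O)OC) in THF at -78 to 0 °C, giving the tertiary carbinol (R)-2-benzyloxy-1,1-bis(2,4,5-trimethoxyphenyl)propan-1-ol F1. Ionic hydrogenation (excess Et3SiH, CF3CO2H, CH2Cl2, -40 °C) then removes the tertiary hydroxyl through the same doubly stabilized C1 cation. Low temperature and excess silane are used so that hydride capture outruns proton loss from C2. The fallback comes back to the route at 18.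

**Step 5.** The exocyclic carbonyl sits next to a branched, crowded C2. Hydride may therefore attack the ring carbonyl instead, which opens the oxazolidinone rather than releasing it.

The fallback sets out from 14 and cleaves with a soft nucleophile before reducing. LiSEt (EtSH, n-BuLi, THF, 0 °C) attacks only the exocyclic carbonyl and is too weakly basic to epimerize C2. It should give S-ethyl (S)-2-benzyloxy-3,3-bis(2,4,5-trimethoxyphenyl)propanethioate F2. LiAlH4 (THF, 0 °C) reduces F2 to the primary alcohol, and the fallback comes back at 16.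

**Step 7.** Three processes could hurt this step:
- Hydride displacement may be slow at a primary carbon shielded by the branched C2 and the diarylmethyl group.
- Sulfur-oxygen cleavage may compete and return the alcohol.
- Aryl methyl ethers may be cleaved if heating becomes necessary.

The fallback sets out from 16 and replaces the polar substitution by a radical reduction that is insensitive to crowding. Appel-type iodination (I2, PPh3, imidazole, CH2Cl2, rt) should give (S)-2-benzyloxy-3-iodo-1,1-bis(2,4,5-trimethoxyphenyl)propane F3. Bu3SnH with catalytic AIBN (toluene, 80 °C) then replaces iodine by hydrogen, and the fallback comes back at 18.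

## Further compounds

F1 | step 4 | (R)-2-benzyloxy-1,1-bis(2,4,5-trimethoxyphenyl)propan-1-ol | C[C@@H](OCc1ccccc1)C(O)(c1cc(OC)c(OC)cc1OC)c1cc(OC)c(OC)cc1OC
F2 | step 5 | S-ethyl (S)-2-benzyloxy-3,3-bis(2,4,5-trimethoxyphenyl)propanethioate | COc1cc(OC)c(C(c2cc(OC)c(OC)cc2OC)[C@@H](C(=O)SCC)OCc2ccccc2)cc1OC
F3 | step 7 | (S)-2-benzyloxy-3-iodo-1,1-bis(2,4,5-trimethoxyphenyl)propane | COc1cc(OC)c(C(c2cc(OC)c(OC)cc2OC)[C@@H](CI)OCc2ccccc2)cc1OC
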